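**Plan**
- Retrosynthesis: the ring A O–CH3 bond is cut first (protecting group). Then, in one operation, the aryl–CHO bond and the diaryl ether C–O bond of ring A are cut, which opens the seven-membered ring C to a depside.
- The depside ester C–O bond is cut next, giving a ring A benzoic acid and a ring B/D chromanone phenol. Ring D is cut at its aryl–acyl and O–CMe2 bonds, back to a methoxyhydroquinone and 3-methylbut-2-enoic acid.
- Forward: the ring A acid is made from 3,5-dimethoxytoluene (steps 1–5). Ring D is annulated onto ring B from 2-methoxy-6-methylphenol (steps 6–10). Esterification joins the halves (steps 11–12), ring C closes with the formyl group installed in the same flask (step 13), and the last methyl ether is removed (step 14).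
- Enabling feature: on ring A the carbons bearing OH, CHO and the ether oxygen are adjacent, with the ester carbon next in line. An aryne across the CHO and ether carbons is polarised by the alkoxy neighbour and held by the ester tether, so the ring B oxygen must end on the ether carbon and the carbanion on the formyl carbon.
- Stereochemistry: the target has no stereocentre and no stereogenic double bond, so nothing has to be set.

Key step: step 13

Remark: ring A is the formyl-bearing benzene ring, ring B the other benzene ring, ring C the seven-membered lactone-ether ring and ring D the dihydropyranone ring; compounds 1, 4, 8, 11, 14 and 18 are assumed to be purchased.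

**Step 1**
Reactants: 1 3,5-dimethoxytoluene
Product: 3 2-iodo-1,3-dimethoxy-5-methylbenzene, via (2,6-dimethoxy-4-methylphenyl)lithium 2 (not isolated)
Conditions: n-BuLi, THF, 0 °C → rt; then I2, −78 °C → rt
Reagents that add atoms: iodine, II
Why: Directed ortho-metalation places lithium on the ring carbon between the two methoxy groups, and iodine quenches the aryllithium at that carbon.

**Step 2**
Reactants: 3 2-iodo-1,3-dimethoxy-5-methylbenzene; 4 N,N-dimethylformamide
Product: 6 3-iodo-2,4-dimethoxy-6-methylbenzaldehyde, via aryl iminium chloride 5 (not isolated)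
Conditions: POCl3, DMF, 0 → 70 °C; then H2O, 50 °C
Reagents that add atoms: N,N-dimethylformamide (4), CN(C)C=O; water, O
Why: Vilsmeier–Haack formylation can only attack the two equivalent free ring carbons (ortho to one methoxy, para to the other), so a single aldehyde should form after hydrolysis of the iminium salt.

**Step 3**
Reactants: 6 3-iodo-2,4-dimethoxy-6-methylbenzaldehyde
Product: 7 2-hydroxy-3-iodo-4-methoxy-6-methylbenzaldehyde
Conditions: BCl3, CH2Cl2, −78 → 0 °C; then H2O
Reagents that add atoms: none
Why: Chelation-controlled Lewis-acid demethylation, in which BCl3 bridges the formyl oxygen and the adjacent methoxy group so that only this methyl ether is cleaved and the methoxy para to the formyl group stays.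

**Step 4**
Reactants: 7 2-hydroxy-3-iodo-4-methoxy-6-methylbenzaldehyde; 8 4-chlorobenzenesulfonyl chloride
Product: 9 2-formyl-6-iodo-5-methoxy-3-methylphenyl 4-chlorobenzenesulfonate
Conditions: 4-ClC6H4SO2Cl, Et3N, DMAP (cat.), CH2Cl2, 0 °C → rt
Reagents that add atoms: 4-chlorobenzenesulfonyl chloride (8), O=S(=O)(Cl)c1ccc(Cl)cc1
Why: O-Sulfonylation of a phenol under amine base with DMAP catalysis, run at the aldehyde stage so that no carboxylic acid competes for the sulfonyl chloride.

**Step 5**
Reactants: 9 2-formyl-6-iodo-5-methoxy-3-methylphenyl 4-chlorobenzenesulfonate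
Product: 10 2-[(4-chlorophenyl)sulfonyloxy]-3-iodo-4-methoxy-6-methylbenzoic acid
Conditions: NaClO2, NaH2PO4, 2-methyl-2-butene, t-BuOH/THF/H2O, rt
Reagents that add atoms: sodium chlorite, [Na+].[O-]Cl=O
Why: Pinnick oxidation converts hindered aryl aldehydes into acids without touching aryl iodide, aryl sulfonate or methyl ether, the alkene removing the hypochlorous acid that could chlorinate the ring.

**Step 6**
Reactants: 11 2-methoxy-6-methylphenol
Product: 12 2-methoxy-6-methyl-1,4-benzoquinone
Conditions: Co(salen) (cat.), O2 (1 atm), DMF, rt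
Reagents that add atoms: dioxygen, O=O
Why: Aerobic phenol-to-para-quinone oxidation catalysed by the divalent cobalt complex Co(salen) delivers oxygen to the free para carbon, both ortho carbons being substituted.

**Step 7**
Reactants: 12 2-methoxy-6-methyl-1,4-benzoquinone
Product: 13 2-methoxy-6-methylbenzene-1,4-diol
Conditions: Na2S2O4, EtOAc/H2O, rt; used without delay
Reagents that add atoms: none
Why: Dithionite reduction of a quinone to its hydroquinone is fast and leaves the methyl ether alone.

**Step 8**
Reactants: 13 2-methoxy-6-methylbenzene-1,4-diol; 14 3-methylbut-2-enoic acid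
Product: 16 6-hydroxy-7-methoxy-2,2,5-trimethylchroman-4-one, via open-chain aryl enone 15 (not isolated)
Conditions: P2O5/MeSO3H, 70 °C
Reagents that add atoms: none
Why: Friedel–Crafts acylation followed by intramolecular oxa-Michael addition, in which the ring carbon para to methoxy and ortho to the 4-hydroxyl is acylated (as in orcinol, where attack between two oxygen substituents is disfavoured) and that hydroxyl then closes ring D onto the enone.

**Step 9**
Reactants: 16 6-hydroxy-7-methoxy-2,2,5-trimethylchroman-4-one
Product: 17 6,7-dihydroxy-2,2,5-trimethylchroman-4-one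
Conditions: BBr3, CH2Cl2, −78 °C → rt; then H2O
Reagents that add atoms: none
Why: BBr3 cleavage of an aryl methyl ether, assisted by the neighbouring phenol that binds boron and delivers it to the methoxy oxygen, should leave the tertiary alkyl aryl ether of ring D intact.

**Step 10**
Reactants: 17 6,7-dihydroxy-2,2,5-trimethylchroman-4-one; 18 4-methoxybenzyl chloride
Product: 19 6-hydroxy-7-[(4-methoxyphenyl)methoxy]-2,2,5-trimethylchroman-4-one
Conditions: 4-MeOC6H4CH2Cl (1.0 equiv), K2CO3 (1.0 equiv), DMF, rt
Reagents that add atoms: 4-methoxybenzyl chloride (18), COc1ccc(CCl)cc1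
Why: Williamson etherification with one equivalent of weak base alkylates the more acidic 7-hydroxyl, which is para to the ketone, while the 6-hydroxyl is less acidic and shielded by the 5-methyl group.

**Step 11**
Reactants: 10 2-[(4-chlorophenyl)sulfonyloxy]-3-iodo-4-methoxy-6-methylbenzoic acid; 19 6-hydroxy-7-[(4-methoxyphenyl)methoxy]-2,2,5-trimethylchroman-4-one
Product: 21 7-[(4-methoxyphenyl)methoxy]-2,2,5-trimethyl-4-oxochroman-6-yl 2-[(4-chlorophenyl)sulfonyloxy]-3-iodo-4-methoxy-6-methylbenzoate, via acid chloride 20 (not isolated)
Conditions: (COCl)2, DMF (cat.), CH2Cl2, 0 °C → rt, evaporate; then 19, Et3N, DMAP (cat.), CH2Cl2, 0 °C → rt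
Reagents that add atoms: none
Why: Esterification of a phenol through the acid chloride, the usual answer to a benzoic acid with two ortho substituents, with ether, sulfonate and iodide inert once the HCl has been evaporated.

**Step 12**
Reactants: 21 the depside 4-methoxybenzyl ether
Product: 22 7-hydroxy-2,2,5-trimethyl-4-oxochroman-6-yl 2-[(4-chlorophenyl)sulfonyloxy]-3-iodo-4-methoxy-6-methylbenzoate
Conditions: TFA, anisole, CH2Cl2, 0 °C
Reagents that add atoms: none
Why: Acidolysis of a 4-methoxybenzyl aryl ether with anisole as cation trap frees the ring B phenol, while the hindered aryl ester, sulfonate, iodide and ketone tolerate cold acid.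

**Step 13**
Reactants: 22 the depside iodo-sulfonate with free ring B phenol; 4 N,N-dimethylformamide
Product: 27 mollicellin B methyl ether (the depsidone with methoxy in place of the ring A hydroxyl), via chloromagnesium phenoxide 23 (not isolated), via magnesiated aryl sulfonate 24 (not isolated), via ring A aryne 25 (not isolated), via arylmagnesium depsidone 26 (not isolated)
Conditions: MeMgCl (1.05 equiv), THF (high dilution), −78 °C; iPrMgCl·LiCl (1.1 equiv), −78 °C; warm to 0 °C; DMF, 0 °C → rt; aq. NH4Cl
Reagents that add atoms: N,N-dimethylformamide (4), CN(C)C=O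
Why: Proposed new method: MeMgCl first removes the phenol proton, iPrMgCl·LiCl then exchanges the iodide at −78 °C, and on warming the arylmagnesium expels the neighbouring sulfonate to give the ring A aryne, to which the ring B phenoxide adds before DMF formylates the resulting arylmagnesium. The closest known reaction type is aryne generation from 2-iodoaryl sulfonates by iodine–magnesium exchange, capture by magnesium thiolates or amides and electrophilic quench of the new arylmagnesium; a phenoxide closing a ring this way has not been shown. Ring C closes in a 7-exo-dig mode, the oxygen attacking the aryne carbon next to the ester-bearing carbon, and no stereocentre is formed. The step needs oxygen at the aryne carbon remote from methoxy and magnesium at the carbon beside it, which is secured twice: the methoxy group polarises the strained triple bond toward attack at the distal carbon, and the ester tether can reach only that carbon. Chemoselectivity toward the organomagnesium species should follow from the ester being flanked by substituents on both of its aryl rings and from the ketone being a vinylogous carboxylate once the para phenoxide exists; the same phenoxide placement is also the thermodynamically preferred one should acyl migration between the two ring B oxygens occur.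

**Step 14**
Reactants: 27 mollicellin B methyl ether
Product: 28 mollicellin B
Conditions: BCl3, CH2Cl2, −78 → 0 °C; then H2O
Reagents that add atoms: none
Why: Chelation-controlled demethylation, in which BCl3 bridges the new formyl oxygen and the flanking methoxy group and cleaves that methyl ether, while the diaryl ether on the other flank has no alkyl group to lose and the lactone and ring D ether survive at low temperature.

**Compound list**
1 | 3,5-dimethoxytoluene | COc1cc(C)cc(OC)c1 | starting material
2 | (2,6-dimethoxy-4-methylphenyl)lithium | [Li]c1c(OC)cc(C)cc1OC | intermediate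
3 | 2-iodo-1,3-dimethoxy-5-methylbenzene | COc1cc(C)cc(OC)c1I | intermediate
4 | N,N-dimethylformamide | CN(C)C=O | starting material
5 | N-[(3-iodo-2,4-dimethoxy-6-methylphenyl)methylidene]-N-methylmethanaminium chloride | C[N+](C)=Cc1c(C)cc(OC)c(I)c1OC.[Cl-] | intermediate
6 | 3-iodo-2,4-dimethoxy-6-methylbenzaldehyde | Cc1cc(OC)c(I)c(OC)c1C=O | intermediate
7 | 2-hydroxy-3-iodo-4-methoxy-6-methylbenzaldehyde | Cc1cc(OC)c(I)c(O)c1C=O | intermediate
8 | 4-chlorobenzenesulfonyl chloride | O=S(=O)(Cl)c1ccc(Cl)cc1 | starting material
9 | 2-formyl-6-iodo-5-methoxy-3-methylphenyl 4-chlorobenzenesulfonate | Cc1cc(OC)c(I)c(OS(=O)(=O)c2ccc(Cl)cc2)c1C=O | intermediate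
10 | 2-[(4-chlorophenyl)sulfonyloxy]-3-iodo-4-methoxy-6-methylbenzoic acid | Cc1cc(OC)c(I)c(OS(=O)(=O)c2ccc(Cl)cc2)c1C(=O)O | intermediate
11 | 2-methoxy-6-methylphenol | COc1cccc(C)c1O | starting material
12 | 2-methoxy-6-methyl-1,4-benzoquinone | COC1=CC(=O)C=C(C)C1=O | intermediate
13 | 2-methoxy-6-methylbenzene-1,4-diol | COc1cc(O)cc(C)c1O | intermediate
14 | 3-methylbut-2-enoic acid | CC(C)=CC(=O)O | starting material
15 | 1-(3,6-dihydroxy-4-methoxy-2-methylphenyl)-3-methylbut-2-en-1-one | COc1cc(O)c(C(=O)C=C(C)C)c(C)c1O | intermediate
16 | 6-hydroxy-7-methoxy-2,2,5-trimethylchroman-4-one | COc1cc2OC(C)(C)CC(=O)c2c(C)c1O | intermediate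
17 | 6,7-dihydroxy-2,2,5-trimethylchroman-4-one | Cc1c(O)c(O)cc2OC(C)(C)CC(=O)c12 | intermediate
18 | 4-methoxybenzyl chloride | COc1ccc(CCl)cc1 | starting material
19 | 6-hydroxy-7-[(4-methoxyphenyl)methoxy]-2,2,5-trimethylchroman-4-one | COc1ccc(COc2cc3OC(C)(C)CC(=O)c3c(C)c2O)cc1 | intermediate
20 | 2-(chlorocarbonyl)-6-iodo-5-methoxy-3-methylphenyl 4-chlorobenzenesulfonate | Cc1cc(OC)c(I)c(OS(=O)(=O)c2ccc(Cl)cc2)c1C(Cl)=O | intermediate
21 | 7-[(4-methoxyphenyl)methoxy]-2,2,5-trimethyl-4-oxochroman-6-yl 2-[(4-chlorophenyl)sulfonyloxy]-3-iodo-4-methoxy-6-methylbenzoate | Cc1cc(OC)c(I)c(OS(=O)(=O)c2ccc(Cl)cc2)c1C(=O)Oc1c(OCc2ccc(OC)cc2)cc2OC(C)(C)CC(=O)c2c1C | intermediate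
22 | 7-hydroxy-2,2,5-trimethyl-4-oxochroman-6-yl 2-[(4-chlorophenyl)sulfonyloxy]-3-iodo-4-methoxy-6-methylbenzoate | Cc1cc(OC)c(I)c(OS(=O)(=O)c2ccc(Cl)cc2)c1C(=O)Oc1c(O)cc2OC(C)(C)CC(=O)c2c1C | intermediate
23 | chloromagnesium phenoxide of 22 | Cc1cc(OC)c(I)c(OS(=O)(=O)c2ccc(Cl)cc2)c1C(=O)Oc1c(O[Mg]Cl)cc2OC(C)(C)CC(=O)c2c1C | intermediate
24 | ring A arylmagnesium chloride of 23 (magnesium in place of iodine, sulfonate retained) | Cc1cc(OC)c([Mg]Cl)c(OS(=O)(=O)c2ccc(Cl)cc2)c1C(=O)Oc1c(O[Mg]Cl)cc2OC(C)(C)CC(=O)c2c1C | intermediate
25 | ring A aryne (triple bond across the former iodide and sulfonate carbons) carrying the ring B chloromagnesium phenoxide | CC1=C(C(=O)Oc2c(O[Mg]Cl)cc3OC(C)(C)CC(=O)c3c2C)C#CC(OC)=C1 | intermediate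
26 | depsidone arylmagnesium chloride (magnesium on the future formyl carbon) | Cc1cc(OC)c([Mg]Cl)c2c1C(=O)Oc1c(cc3c(c1C)C(=O)CC(C)(C)O3)O2 | intermediate
27 | mollicellin B methyl ether | Cc1cc(OC)c(C=O)c2c1C(=O)Oc1c(cc3c(c1C)C(=O)CC(C)(C)O3)O2 | intermediate
28 | mollicellin B | Cc1cc(O)c(C=O)c2c1C(=O)Oc1c(cc3c(c1C)C(=O)CC(C)(C)O3)O2 | target

**Step count**
Total steps: 14. Longest linear sequence: 9 steps (steps 1–5 then 11–14, or steps 6–10 then 11–14).

**Steps most likely to fail**

1. Step 13 (proposed method). The magnesium phenoxide may add to the aryne too slowly, so that intermolecular aryne capture or carbonyl addition by the organomagnesium species takes over. Fallback by known chemistry, setting out from 22: the same deprotonation and iodine–magnesium exchange are run at −78 °C, but DMF is added before any warming. This should formylate the still intact magnesiated sulfonate and give 7-hydroxy-2,2,5-trimethyl-4-oxochroman-6-yl 2-[(4-chlorophenyl)sulfonyloxy]-3-formyl-4-methoxy-6-methylbenzoate F1. Cs2CO3 in DMSO at 25–60 °C should then close ring C by intramolecular nucleophilic aromatic substitution, the sulfonate leaving from a carbon activated by the ortho formyl and ortho ester groups. Attack at carbon passes through a seven-membered transition state, attack at sulfur through a nine-membered one. The route is rejoined at 27.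

2. Step 11. Acyl transfer between an acid chloride with two ortho substituents and a phenol flanked on both sides may be slow, leaving room for sulfonyl transfer to the phenoxide or for hydrolysis of the acid chloride. Fallback, setting out from 7: Pinnick oxidation should give 2-hydroxy-3-iodo-4-methoxy-6-methylbenzoic acid F2. Acetone with trifluoroacetic anhydride and TFA should convert it into 8-iodo-7-methoxy-2,2,5-trimethyl-4H-1,3-benzodioxin-4-one F3. In F3 the ortho oxygen is tied back and the carbonyl is activated. The sodium phenoxide of 19 (NaH, THF, 0 → 50 °C) should open it with loss of acetone to 7-[(4-methoxyphenyl)methoxy]-2,2,5-trimethyl-4-oxochroman-6-yl 2-hydroxy-3-iodo-4-methoxy-6-methylbenzoate F4. Its single free hydroxyl is then sulfonylated with 8 (Et3N, DMAP, CH2Cl2), rejoining the route at 21.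

3. Step 8. In the hot acidic dehydrating medium the electron-rich hydroquinone may be sulfonated or oxidised, or the reaction may stop at the aryl ester without carbon acylation. Fallback, setting out from 13: Friedel–Crafts acetylation with acetic acid and BF3·OEt2 at 90 °C should give 1-(3,6-dihydroxy-4-methoxy-2-methylphenyl)ethan-1-one F5, which can be purified and its substitution pattern checked. A Kabbe condensation with acetone and pyrrolidine in refluxing ethanol (enamine aldol, then oxa-Michael closure) should then build ring D and rejoin the route at 16.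

**Further compounds**
F1 | step 13 | 7-hydroxy-2,2,5-trimethyl-4-oxochroman-6-yl 2-[(4-chlorophenyl)sulfonyloxy]-3-formyl-4-methoxy-6-methylbenzoate | Cc1cc(OC)c(C=O)c(OS(=O)(=O)c2ccc(Cl)cc2)c1C(=O)Oc1c(O)cc2OC(C)(C)CC(=O)c2c1C
F2 | step 11 | 2-hydroxy-3-iodo-4-methoxy-6-methylbenzoic acid | Cc1cc(OC)c(I)c(O)c1C(=O)O
F3 | step 11 | 8-iodo-7-methoxy-2,2,5-trimethyl-4H-1,3-benzodioxin-4-one | Cc1cc(OC)c(I)c2OC(C)(C)OC(=O)c12
F4 | step 11 | 7-[(4-methoxyphenyl)methoxy]-2,2,5-trimethyl-4-oxochroman-6-yl 2-hydroxy-3-iodo-4-methoxy-6-methylbenzoate | Cc1cc(OC)c(I)c(O)c1C(=O)Oc1c(OCc2ccc(OC)cc2)cc2OC(C)(C)CC(=O)c2c1C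
F5 | step 8 | 1-(3,6-dihydroxy-4-methoxy-2-methylphenyl)ethan-1-one | COc1cc(O)c(C(C)=O)c(C)c1O
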